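**Plan**

1. Retrosynthesis: after removing the pyrazinone O-benzyl and lactam N-(4-methoxybenzyl) groups, the oxindole C3–C3a bond is cut, then the anilide N–C(O) bond, the pyrazine–vinyl C–C bond and the arene–prenyl bond.
2. Enabling feature: C3 is a tertiary benzylic carbon between the lactam carbonyl C2 and arene carbon C3a, so the five-membered ring N1–C2–C3–C3a–C7a can close by arylating the α-carbon of an acrylanilide from the ortho C–Br bond, with a hydride ending the sequence.
3. Forward, aniline half: 2-bromoaniline is N-propargylated, semi-hydrogenated and rearranged (aza-Claisen) to 2-bromo-6-prenylaniline.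
4. Forward, pyrazine half: 3-methylpyrazin-2(1H)-one is brominated, O-benzylated, methoxylated, brominated again and coupled with acrylic acid.
5. The halves are joined as the anilide, N-benzylated, and the lactam ring (the only ring formed) is closed; two non-basic deprotections follow.
6. Stereochemistry: the single stereocentre C3 (S) comes from a chiral bisphosphine on palladium in the ring closure.

Key step: step 11

Assumption: the sense of induction of this new cyclisation cannot be read from precedent; the route is written for the BINAP enantiomer giving 3S.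

**Route**

Step 1
Reactants: 1 2-bromoaniline; 2 3-chloro-3-methylbut-1-yne
Product: 3 2-bromo-N-(2-methylbut-3-yn-2-yl)aniline
Conditions: CuCl (10 mol%), Et3N, THF, 0 °C → rt
Reagents that add atoms: none
Why: Copper-catalysed propargylic substitution (through a copper allenylidene-type intermediate) puts the tertiary propargylic carbon on the aniline nitrogen, and the bulk of the new group stops the reaction at monoalkylation.

Step 2
Reactants: 3 2-bromo-N-(2-methylbut-3-yn-2-yl)aniline
Product: 4 2-bromo-N-(2-methylbut-3-en-2-yl)aniline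
Conditions: H2 (1 atm), Pd/CaCO3 poisoned with Pb(OAc)2, quinoline, EtOAc, rt
Reagents that add atoms: none
Why: Lindlar semi-hydrogenation stops at the alkene on the lead-poisoned catalyst and leaves the aryl C–Br bond untouched.

Step 3
Reactants: 4 2-bromo-N-(2-methylbut-3-en-2-yl)aniline
Product: 5 2-bromo-6-(3-methylbut-2-en-1-yl)aniline
Conditions: p-TsOH·H2O (20 mol%), MeCN/H2O (10:1), 80 °C
Reagents that add atoms: none
Why: An acid-accelerated aromatic aza-Claisen ([3,3]) rearrangement carries the allyl group from nitrogen to the free ortho carbon with allylic transposition to the prenyl group; a shift to the bromine-bearing ortho carbon cannot rearomatise and reverts, so only C6 is substituted.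

Step 4
Reactants: 6 3-methylpyrazin-2(1H)-one
Product: 7 5-bromo-3-methylpyrazin-2(1H)-one
Conditions: NBS, DMF, 0 °C → rt, dark
Reagents that add atoms: N-bromosuccinimide, O=C1CCC(=O)N1Br
Why: Electrophilic aromatic bromination takes place at C5, the β-carbon of the N1–C6=C5 enamide and para to the carbonyl carbon, since C3 is blocked by the methyl group.

Step 5
Reactants: 7 5-bromo-3-methylpyrazin-2(1H)-one
Product: 8 2-(benzyloxy)-5-bromo-3-methylpyrazine
Conditions: BnBr, Ag2CO3, toluene, 60 °C, dark
Reagents that add atoms: benzyl bromide, BrCc1ccccc1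
Why: Silver-assisted O-alkylation of the ambident lactam (as for 2-pyridones) should give the benzyl lactim ether in preference to the N-benzyl lactam.

Step 6
Reactants: 8 2-(benzyloxy)-5-bromo-3-methylpyrazine
Product: 9 2-(benzyloxy)-5-methoxy-3-methylpyrazine
Conditions: MeOH, Pd2(dba)3 (1.5 mol%), tBuBrettPhos (4 mol%), NaOtBu, 1,4-dioxane, 50 °C
Reagents that add atoms: methanol, CO
Why: Palladium-catalysed C–O cross-coupling (Buchwald-type etherification) replaces the heteroaryl bromide by methoxide, the bulky biarylphosphine promoting C–O reductive elimination under conditions too mild for exchange of the benzyloxy group.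

Step 7
Reactants: 9 2-(benzyloxy)-5-methoxy-3-methylpyrazine
Product: 10 2-(benzyloxy)-6-bromo-5-methoxy-3-methylpyrazine
Conditions: NBS, DMF, rt, dark
Reagents that add atoms: N-bromosuccinimide, O=C1CCC(=O)N1Br
Why: Electrophilic aromatic bromination goes to the only ring C–H, which is ortho to the methoxy group and para to the methyl group, while a polar solvent and exclusion of light hold back radical bromination of the methyl group.

Step 8
Reactants: 10 2-(benzyloxy)-6-bromo-5-methoxy-3-methylpyrazine; 11 acrylic acid
Product: 12 (E)-3-[6-(benzyloxy)-3-methoxy-5-methylpyrazin-2-yl]prop-2-enoic acid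
Conditions: Pd(OAc)2 (5 mol%), P(o-tol)3 (10 mol%), Et3N, DMF, 100 °C; acidic work-up
Reagents that add atoms: none
Why: Mizoroki–Heck reaction of the heteroaryl bromide with acrylic acid gives the (E)-acrylic acid through syn insertion and syn β-hydride elimination.

Step 9
Reactants: 12 (E)-3-[6-(benzyloxy)-3-methoxy-5-methylpyrazin-2-yl]prop-2-enoic acid; 5 2-bromo-6-(3-methylbut-2-en-1-yl)aniline
Product: 14 (E)-3-[6-(benzyloxy)-3-methoxy-5-methylpyrazin-2-yl]-N-[2-bromo-6-(3-methylbut-2-en-1-yl)phenyl]prop-2-enamide, via acyl chloride 13 (not isolated)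
Conditions: 1-chloro-N,N,2-trimethylprop-1-en-1-amine, CH2Cl2, 0 °C → rt; then 5, pyridine, DMAP (cat.), 0 → 40 °C
Reagents that add atoms: none
Why: The acid is converted to its chloride under neutral conditions by the α-chloroenamine and then acylates the hindered, weakly nucleophilic aniline (pyridine/DMAP-assisted N-acylation), conditions that spare the benzyl lactim ether and the prenyl group.

Step 10
Reactants: 14 (E)-3-[6-(benzyloxy)-3-methoxy-5-methylpyrazin-2-yl]-N-[2-bromo-6-(3-methylbut-2-en-1-yl)phenyl]prop-2-enamide
Product: 15 (E)-3-[6-(benzyloxy)-3-methoxy-5-methylpyrazin-2-yl]-N-[2-bromo-6-(3-methylbut-2-en-1-yl)phenyl]-N-(4-methoxybenzyl)prop-2-enamide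
Conditions: NaH, DMF, 0 °C; then 4-methoxybenzyl chloride, Bu4NI (cat.), 0 °C → rt
Reagents that add atoms: 4-methoxybenzyl chloride, COc1ccc(CCl)cc1
Why: SN2 alkylation of the sodium amidate at nitrogen installs the 4-methoxybenzyl group, which turns the anilide into the rotamer with the aryl ring cis to the alkene and can later be removed oxidatively.

Step 11
Reactants: 15 (E)-3-[6-(benzyloxy)-3-methoxy-5-methylpyrazin-2-yl]-N-[2-bromo-6-(3-methylbut-2-en-1-yl)phenyl]-N-(4-methoxybenzyl)prop-2-enamide
Product: 16 (S)-3-{[6-(benzyloxy)-3-methoxy-5-methylpyrazin-2-yl]methyl}-1-(4-methoxybenzyl)-7-(3-methylbut-2-en-1-yl)indolin-2-one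
Conditions: Pd(OAc)2 (5 mol%), BINAP (10 mol%, whichever enantiomer delivers 3S), HCO2Na (3 equiv), 1,4-dioxane/H2O (10:1), degassed, 90 °C
Reagents that add atoms: none
Why: Proposed new method: zerovalent palladium inserts into the aryl C–Br bond, the arylpalladium adds syn across the acrylamide C=C so that C3a bonds to the amide α-carbon (the future C3), and the alkylpalladium left on the pyrazinyl-bearing carbon takes up formate, loses CO2 and reductively eliminates the C–H bond. The closest known reaction type is the enantioselective palladium-catalysed reductive Heck cyclisation of N-aryl α-substituted acrylamides to 3,3-disubstituted oxindoles, in which the alkylpalladium has no β-hydrogen; the step here goes beyond it because C3 keeps a hydrogen. The five-membered lactam ring N1–C2–C3–C3a–C7a closes in the 5-exo-trig mode. C3 is set by BINAP on palladium: the catalyst is expected to choose between the two N–aryl rotamers of 15, which should interconvert at 90 °C, when it inserts into the C–Br bond, and the arylpalladium can then reach only one face of the alkene, so the choice is carried from the axis to C3. The step needs 5-exo over 6-endo addition, which the short anilide tether and the N-benzyl-enforced rotamer secure, and hydride capture over β-hydride elimination, which aza-benzyl bonding of palladium to the pyrazine, chelation by the lactam carbonyl that holds C3–H out of the syn-coplanar position and an excess of formate favour. The weakly basic aqueous formate medium is chosen so that the acidic C3–H of 16 is not exchanged once set.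

Step 12
Reactants: 16 (S)-3-{[6-(benzyloxy)-3-methoxy-5-methylpyrazin-2-yl]methyl}-1-(4-methoxybenzyl)-7-(3-methylbut-2-en-1-yl)indolin-2-one
Product: 17 (S)-3-{[6-(benzyloxy)-3-methoxy-5-methylpyrazin-2-yl]methyl}-7-(3-methylbut-2-en-1-yl)indolin-2-one
Conditions: (NH4)2Ce(NO3)6 (3 equiv), MeCN/H2O (3:1), 0 °C
Reagents that add atoms: none
Why: Oxidative N-debenzylation: tetravalent cerium oxidises the anisyl ring, the most electron-rich arene present, to a radical cation that collapses to an N-acyliminium ion and is hydrolysed to the N–H lactam and anisaldehyde, and the cold acidic medium should leave C3, the prenyl group and the benzyl lactim ether unchanged.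

Step 13
Reactants: 17 (S)-3-{[6-(benzyloxy)-3-methoxy-5-methylpyrazin-2-yl]methyl}-7-(3-methylbut-2-en-1-yl)indolin-2-one
Product: 18 astepyrazinol B, (S)-3-[(3-methoxy-5-methyl-6-oxo-1,6-dihydropyrazin-2-yl)methyl]-7-(3-methylbut-2-en-1-yl)indolin-2-one
Conditions: BCl3 (3 equiv), pentamethylbenzene (5 equiv), CH2Cl2, −78 °C; MeOH quench
Reagents that add atoms: none
Why: Lewis-acid cleavage of the benzyl lactim ether by BCl3 with pentamethylbenzene as a non-basic trap for the benzyl cation frees the pyrazinone at −78 °C, where the methyl lactim ether, the prenyl alkene and the C3 stereocentre should survive.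

**Compound list**

1 | 2-bromoaniline | Nc1ccccc1Br | starting material
2 | 3-chloro-3-methylbut-1-yne | C#CC(C)(C)Cl | starting material
3 | 2-bromo-N-(2-methylbut-3-yn-2-yl)aniline | C#CC(C)(C)Nc1ccccc1Br | intermediate
4 | 2-bromo-N-(2-methylbut-3-en-2-yl)aniline | C=CC(C)(C)Nc1ccccc1Br | intermediate
5 | 2-bromo-6-(3-methylbut-2-en-1-yl)aniline | CC(C)=CCc1cccc(Br)c1N | intermediate
6 | 3-methylpyrazin-2(1H)-one | Cc1ncc[nH]c1=O | starting material
7 | 5-bromo-3-methylpyrazin-2(1H)-one | Cc1nc(Br)c[nH]c1=O | intermediate
8 | 2-(benzyloxy)-5-bromo-3-methylpyrazine | Cc1nc(Br)cnc1OCc1ccccc1 | intermediate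
9 | 2-(benzyloxy)-5-methoxy-3-methylpyrazine | COc1cnc(OCc2ccccc2)c(C)n1 | intermediate
10 | 2-(benzyloxy)-6-bromo-5-methoxy-3-methylpyrazine | COc1nc(C)c(OCc2ccccc2)nc1Br | intermediate
11 | acrylic acid | C=CC(=O)O | starting material
12 | (E)-3-[6-(benzyloxy)-3-methoxy-5-methylpyrazin-2-yl]prop-2-enoic acid | COc1nc(C)c(OCc2ccccc2)nc1/C=C/C(=O)O | intermediate
13 | (E)-3-[6-(benzyloxy)-3-methoxy-5-methylpyrazin-2-yl]prop-2-enoyl chloride | COc1nc(C)c(OCc2ccccc2)nc1/C=C/C(=O)Cl | intermediate
14 | (E)-3-[6-(benzyloxy)-3-methoxy-5-methylpyrazin-2-yl]-N-[2-bromo-6-(3-methylbut-2-en-1-yl)phenyl]prop-2-enamide | COc1nc(C)c(OCc2ccccc2)nc1/C=C/C(=O)Nc1c(Br)cccc1CC=C(C)C | intermediate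
15 | (E)-3-[6-(benzyloxy)-3-methoxy-5-methylpyrazin-2-yl]-N-[2-bromo-6-(3-methylbut-2-en-1-yl)phenyl]-N-(4-methoxybenzyl)prop-2-enamide | COc1nc(C)c(OCc2ccccc2)nc1/C=C/C(=O)N(Cc1ccc(OC)cc1)c1c(Br)cccc1CC=C(C)C | intermediate
16 | (S)-3-{[6-(benzyloxy)-3-methoxy-5-methylpyrazin-2-yl]methyl}-1-(4-methoxybenzyl)-7-(3-methylbut-2-en-1-yl)indolin-2-one | COc1nc(C)c(OCc2ccccc2)nc1C[C@@H]1C(=O)N(Cc3ccc(OC)cc3)c2c(CC=C(C)C)cccc21 | intermediate
17 | (S)-3-{[6-(benzyloxy)-3-methoxy-5-methylpyrazin-2-yl]methyl}-7-(3-methylbut-2-en-1-yl)indolin-2-one | COc1nc(C)c(OCc2ccccc2)nc1C[C@@H]1C(=O)Nc2c(CC=C(C)C)cccc21 | intermediate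
18 | astepyrazinol B, (S)-3-[(3-methoxy-5-methyl-6-oxo-1,6-dihydropyrazin-2-yl)methyl]-7-(3-methylbut-2-en-1-yl)indolin-2-one | COc1nc(C)c(=O)[nH]c1C[C@@H]1C(=O)Nc2c(CC=C(C)C)cccc21 | target

**Step count**

Total: 13 steps. Longest linear sequence: 10 steps (6 → 18, steps 4 to 13); the aniline branch (steps 1 to 3) joins at step 9.

**Steps most likely to fail**

Step 11. Three processes may defeat it: β-hydride elimination of the alkylpalladium may outrun hydride transfer; turnover of the N–aryl axis may be too slow for the catalyst to funnel both rotamers into one enantiomer; and formate may exchange the C3–H after it is set. The fallback sets out from 15 and uses known chemistry only. An ordinary Mizoroki–Heck cyclisation (Pd(OAc)2, PPh3, Et3N, MeCN, 80 °C) should give, by syn addition and syn elimination, (Z)-3-{[6-(benzyloxy)-3-methoxy-5-methylpyrazin-2-yl]methylidene}-1-(4-methoxybenzyl)-7-(3-methylbut-2-en-1-yl)indolin-2-one F1, in which no stereocentre and no axis problem remain. Enantioselective hydrogenation of the conjugated exocyclic C=C with [Rh(cod)2]BF4 and a chiral bisphosphine under H2, a known reaction class for α-alkylidene lactams, then sets C3. The isolated prenyl alkene has no coordinating group and should not be reduced. The route is rejoined at 16.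

Step 12. The oxidative debenzylation may stall, or it may spill over into oxidation of the prenyl alkene or of the enolisable C3 position. The fallback sets out from 14 and replaces the oxidatively cleaved group by an acid-labile one. Alkylation of 14 with freshly prepared 2,4-dimethoxybenzyl chloride (NaH, DMF) gives (E)-3-[6-(benzyloxy)-3-methoxy-5-methylpyrazin-2-yl]-N-[2-bromo-6-(3-methylbut-2-en-1-yl)phenyl]-N-(2,4-dimethoxybenzyl)prop-2-enamide F2. The formate-terminated cyclisation of step 11 then gives (S)-3-{[6-(benzyloxy)-3-methoxy-5-methylpyrazin-2-yl]methyl}-1-(2,4-dimethoxybenzyl)-7-(3-methylbut-2-en-1-yl)indolin-2-one F3. The more readily ionised benzyl group is removed with TFA and anisole in CH2Cl2 at 0 °C, without any oxidant, and the route is rejoined at 17.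

Step 7. Electrophilic substitution at the lone ring C–H may be too slow on the electron-poor diazine, so that radical bromination of the C3 methyl group takes over. The fallback sets out from 9 and moves the bromination to the more nucleophilic lactam tautomer. Hydrogenolysis (H2, Pd/C, EtOAc) gives 5-methoxy-3-methylpyrazin-2(1H)-one F4. NBS in DMF at 0 °C brominates the enol-ether carbon C6, as in step 4, to give 6-bromo-5-methoxy-3-methylpyrazin-2(1H)-one F5. Silver-assisted O-benzylation (Ag2CO3, BnBr), as in step 5, returns to the route at 10.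

**Further compounds**

F1 | step 11 | (Z)-3-{[6-(benzyloxy)-3-methoxy-5-methylpyrazin-2-yl]methylidene}-1-(4-methoxybenzyl)-7-(3-methylbut-2-en-1-yl)indolin-2-one | COc1nc(C)c(OCc2ccccc2)nc1/C=C1\C(=O)N(Cc3ccc(OC)cc3)c2c(CC=C(C)C)cccc21
F2 | step 12 | (E)-3-[6-(benzyloxy)-3-methoxy-5-methylpyrazin-2-yl]-N-[2-bromo-6-(3-methylbut-2-en-1-yl)phenyl]-N-(2,4-dimethoxybenzyl)prop-2-enamide | COc1nc(C)c(OCc2ccccc2)nc1/C=C/C(=O)N(Cc1ccc(OC)cc1OC)c1c(Br)cccc1CC=C(C)C
F3 | step 12 | (S)-3-{[6-(benzyloxy)-3-methoxy-5-methylpyrazin-2-yl]methyl}-1-(2,4-dimethoxybenzyl)-7-(3-methylbut-2-en-1-yl)indolin-2-one | COc1nc(C)c(OCc2ccccc2)nc1C[C@@H]1C(=O)N(Cc3ccc(OC)cc3OC)c2c(CC=C(C)C)cccc21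
F4 | step 7 | 5-methoxy-3-methylpyrazin-2(1H)-one | COc1c[nH]c(=O)c(C)n1
F5 | step 7 | 6-bromo-5-methoxy-3-methylpyrazin-2(1H)-one | COc1nc(C)c(=O)[nH]c1Br
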